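**Strategy.** Prebarbigerone is disconnected at C4, the single carbonyl carbon of the pyranone ring (ring C), which lies between C4a of ring A and the benzylic C3 that carries ring B. A palladium-catalysed carbonylative Negishi coupling supplies C4 as carbon monoxide and forms both C4a–C4 and C4–C3 in one operation, giving the complete deoxybenzoin without closing a ring. The electrophile is a 1,2,3,4-tetrasubstituted aryl iodide (iodine at the future C4a, MOM-protected O1, C8 prenyl, C7 methoxy) built by two directed lithiations. The nucleophile is 2,4,5-trimethoxybenzylzinc chloride. C2 is then added with DMF dimethyl acetal, and acid frees the phenol to close ring C.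

Key step: step 7

Remark: the target has no stereocentre and no stereogenic double bond, so it is achiral and the route needs no stereocontrol.

**Step 1**
Reactants: 1 3-methoxyphenol
Product: 2 1-methoxy-3-(methoxymethoxy)benzene
Conditions: MOMCl, i-Pr2NEt, CH2Cl2, 0 °C → rt
Reagents that add atoms: chloromethyl methyl ether (MOMCl), COCCl
Why: O-alkylation of the phenol by the highly electrophilic α-chloro ether under amine base (Williamson-type) should give the MOM ether, which later serves as the stronger ortho-directing group.

**Step 2**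
Reactants: 2 1-methoxy-3-(methoxymethoxy)benzene; 3 prenyl bromide (1-bromo-3-methylbut-2-ene)
Product: 5 1-methoxy-3-(methoxymethoxy)-2-(3-methylbut-2-enyl)benzene, via C2-aryllithium 4 (not isolated)
Conditions: n-BuLi, THF, 0 °C → rt; then 3, −78 °C → rt
Reagents that add atoms: none
Why: Directed ortho-metalation occurs at C2, the position flanked by both oxygen directors, and the 2,6-dialkoxyaryllithium should be alkylated by the primary allylic bromide in an SN2 sense at the unhindered CH2 terminus.

**Step 3**
Reactants: 5 1-methoxy-3-(methoxymethoxy)-2-(3-methylbut-2-enyl)benzene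
Product: 7 1-iodo-4-methoxy-2-(methoxymethoxy)-3-(3-methylbut-2-enyl)benzene, via C4-aryllithium 6 (not isolated)
Conditions: s-BuLi, TMEDA, THF, −78 °C; then I2, THF, −78 °C → rt; aq. Na2S2O3
Reagents that add atoms: iodine, II
Why: In this second directed ortho-metalation C2 is blocked and the chelating OMOM group outranks OMe as director, so kinetic lithiation at −78 °C should occur at C4 rather than C6 or the benzylic–allylic CH2, and iodinolysis places iodine at the future C4a.

**Step 4**
Reactants: 8 2,4,5-trimethoxybenzaldehyde
Product: 9 (2,4,5-trimethoxyphenyl)methanol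
Conditions: NaBH4, MeOH, 0 °C → rt
Reagents that add atoms: none
Why: Borohydride reduction of an aryl aldehyde to the benzylic alcohol is routine and touches nothing else.

**Step 5**
Reactants: 9 (2,4,5-trimethoxyphenyl)methanol
Product: 10 1-(chloromethyl)-2,4,5-trimethoxybenzene
Conditions: SOCl2, CH2Cl2, 0 °C; volatiles removed, crude chloride used at once
Reagents that add atoms: thionyl chloride, O=S(Cl)Cl
Why: Deoxychlorination through the chlorosulfite is fast for an electron-rich benzylic alcohol at 0 °C, and immediate use of the labile chloride avoids self-alkylation.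

**Step 6**
Reactants: 10 1-(chloromethyl)-2,4,5-trimethoxybenzene
Product: 11 2,4,5-trimethoxybenzylzinc chloride (LiCl-complexed THF solution, titrated with iodine and used directly)
Conditions: Zn dust (activated with BrCH2CH2Br, TMSCl), LiCl, THF, 25 °C
Reagents that add atoms: zinc, [Zn]
Why: LiCl-promoted oxidative insertion of zinc into a benzylic C–Cl bond (Knochel conditions) proceeds at room temperature with little Wurtz homocoupling, also for methoxy-rich rings.

**Step 7**
Reactants: 7 1-iodo-4-methoxy-2-(methoxymethoxy)-3-(3-methylbut-2-enyl)benzene; 11 2,4,5-trimethoxybenzylzinc chloride; 12 carbon monoxide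
Product: 13 1-[4-methoxy-2-(methoxymethoxy)-3-(3-methylbut-2-enyl)phenyl]-2-(2,4,5-trimethoxyphenyl)ethanone
Conditions: Pd2(dba)3 (2.5 mol %), Xantphos (6 mol %), CO (3 bar), THF, 45 °C, slow addition of 11 (1.5 equiv)
Reagents that add atoms: none
Why: Pd(0) inserts into the C–I bond of 7, CO coordinates and migrates to give the aroylpalladium(II) iodide, and transmetalation from 11 followed by reductive elimination releases ketone 13, so C4a–C4 and C4–C3 form in one catalytic cycle. The closest known reaction type is the carbonylative Negishi coupling of aryl iodides with benzylic or alkyl zinc halides, which gives aryl benzyl ketones (deoxybenzoins). No ring is closed and no stereocentre is created. The selectivity needed is CO insertion ahead of transmetalation, since direct coupling would give the diarylmethane; the ortho-OMOM group slows transmetalation at the crowded arylpalladium while the small CO still inserts, the wide-bite-angle diphosphine favours the acyl pathway, and slow addition of 11 under CO pressure keeps the zinc reagent scarce. The prenyl alkene is trisubstituted and meta to the palladated carbon, so no Heck-type cyclisation is possible, and the MOM and methyl ethers are inert to the neutral organozinc.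

**Step 8**
Reactants: 13 1-[4-methoxy-2-(methoxymethoxy)-3-(3-methylbut-2-enyl)phenyl]-2-(2,4,5-trimethoxyphenyl)ethanone
Product: 14 (E)-3-(dimethylamino)-1-[4-methoxy-2-(methoxymethoxy)-3-(3-methylbut-2-enyl)phenyl]-2-(2,4,5-trimethoxyphenyl)prop-2-en-1-one (drawn as the E isomer expected for such push–pull enaminones; the geometry is labile and is lost in step 9)
Conditions: Me2NCH(OMe)2, toluene, 100 °C
Reagents that add atoms: N,N-dimethylformamide dimethyl acetal, COC(OC)N(C)C
Why: Condensation of the doubly activated methylene (α to the ketone and to ring B) with the amide acetal should give the enaminone with loss of two methanol, installing the future C2 at the aldehyde oxidation level.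

**Step 9**
Reactants: 14 (E)-3-(dimethylamino)-1-[4-methoxy-2-(methoxymethoxy)-3-(3-methylbut-2-enyl)phenyl]-2-(2,4,5-trimethoxyphenyl)prop-2-en-1-one
Product: 16 prebarbigerone [7-methoxy-8-(3-methylbut-2-enyl)-3-(2,4,5-trimethoxyphenyl)chromen-4-one], via phenol enaminone 15 (not isolated)
Conditions: HCl (1 M in MeOH, 2 equiv), 40 °C; aq. NaHCO3 work-up
Reagents that add atoms: none
Why: Acidic methanolysis of the MOM acetal frees the C8a phenol, which should add to the iminium-activated β-carbon of the enaminone and expel dimethylamine (addition–elimination chromone closure) faster than it can add to the neighbouring prenyl alkene.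

**Compound list**

1 | 3-methoxyphenol | COc1cccc(O)c1 | starting material
2 | 1-methoxy-3-(methoxymethoxy)benzene | COCOc1cccc(OC)c1 | intermediate
3 | prenyl bromide (1-bromo-3-methylbut-2-ene) | CC(C)=CCBr | starting material
4 | C2-aryllithium: 2-lithio-1-methoxy-3-(methoxymethoxy)benzene (not isolated) | [Li]c1c(OC)cccc1OCOC | intermediate
5 | 1-methoxy-3-(methoxymethoxy)-2-(3-methylbut-2-enyl)benzene | COCOc1cccc(OC)c1CC=C(C)C | intermediate
6 | C4-aryllithium: [4-methoxy-2-(methoxymethoxy)-3-(3-methylbut-2-enyl)phenyl]lithium (not isolated) | COCOc1c([Li])ccc(OC)c1CC=C(C)C | intermediate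
7 | 1-iodo-4-methoxy-2-(methoxymethoxy)-3-(3-methylbut-2-enyl)benzene | COCOc1c(I)ccc(OC)c1CC=C(C)C | intermediate
8 | 2,4,5-trimethoxybenzaldehyde | COc1cc(OC)c(C=O)cc1OC | starting material
9 | (2,4,5-trimethoxyphenyl)methanol | COc1cc(OC)c(CO)cc1OC | intermediate
10 | 1-(chloromethyl)-2,4,5-trimethoxybenzene | COc1cc(OC)c(CCl)cc1OC | intermediate
11 | 2,4,5-trimethoxybenzylzinc chloride (THF solution) | COc1cc(OC)c(C[Zn]Cl)cc1OC | intermediate
12 | carbon monoxide | [C-]#[O+] | starting material
13 | 1-[4-methoxy-2-(methoxymethoxy)-3-(3-methylbut-2-enyl)phenyl]-2-(2,4,5-trimethoxyphenyl)ethanone | COCOc1c(CC=C(C)C)c(OC)ccc1C(=O)Cc1cc(OC)c(OC)cc1OC | intermediate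
14 | (E)-3-(dimethylamino)-1-[4-methoxy-2-(methoxymethoxy)-3-(3-methylbut-2-enyl)phenyl]-2-(2,4,5-trimethoxyphenyl)prop-2-en-1-one | CN(C)/C=C(/C(=O)c1ccc(OC)c(CC=C(C)C)c1OCOC)c1cc(OC)c(OC)cc1OC | intermediate
15 | phenol enaminone: (E)-3-(dimethylamino)-1-[2-hydroxy-4-methoxy-3-(3-methylbut-2-enyl)phenyl]-2-(2,4,5-trimethoxyphenyl)prop-2-en-1-one (not isolated) | CN(C)/C=C(/C(=O)c1ccc(OC)c(CC=C(C)C)c1O)c1cc(OC)c(OC)cc1OC | intermediate
16 | prebarbigerone, 7-methoxy-8-(3-methylbut-2-enyl)-3-(2,4,5-trimethoxyphenyl)chromen-4-one | COc1cc(OC)c(-c2coc3c(CC=C(C)C)c(OC)ccc3c2=O)cc1OC | target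

**Step count.** Total: 9 steps. Longest linear sequence: 6 steps (steps 1–3 then 7–9; the B-ring branch, steps 4–6 then 7–9, is equally long).

**Steps most likely to fail**

1. Step 7. The risk is direct aryl–benzyl cross-coupling overtaking CO insertion, or stalling at the hindered aroylpalladium stage. The fallback sets out from 7 and returns at 13. Iodine–magnesium exchange of 7 (i-PrMgCl·LiCl, THF, 0 °C) should give [4-methoxy-2-(methoxymethoxy)-3-(3-methylbut-2-enyl)phenyl]magnesium chloride F1. Quenching with DMF gives 4-methoxy-2-(methoxymethoxy)-3-(3-methylbut-2-enyl)benzaldehyde F2. Uncatalysed 1,2-addition of benzylzinc chloride 11 (THF, 25 °C) then gives racemic 1-[4-methoxy-2-(methoxymethoxy)-3-(3-methylbut-2-enyl)phenyl]-2-(2,4,5-trimethoxyphenyl)ethanol F3. Dess–Martin oxidation (NaHCO3, CH2Cl2) returns ketone 13. The carbonyl carbon then comes from DMF instead of CO.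

2. Step 3. The risk is deprotonation at the benzylic–allylic CH2 of the prenyl group, or lithiation ortho to OMe, in place of C4 lithiation. The fallback sets out from 1 and returns at 7, and no organolithium ever meets the prenyl group. Iodination of 1 ortho to OH and para to OMe (I2, NaHCO3, aq. THF) gives 2-iodo-5-methoxyphenol F4, which can also be purchased. O-Allylation (allyl bromide, K2CO3, acetone) gives 1-iodo-4-methoxy-2-(prop-2-enyloxy)benzene F5. Aromatic Claisen rearrangement (PhNEt2, 190 °C) can deliver the allyl group only to the one free ortho carbon, giving 6-iodo-3-methoxy-2-(prop-2-enyl)phenol F6. MOM protection (MOMCl, i-Pr2NEt, CH2Cl2) gives 1-iodo-4-methoxy-2-(methoxymethoxy)-3-(prop-2-enyl)benzene F7. Cross-metathesis with 2-methylbut-2-ene (Grubbs II, CH2Cl2, 40 °C) converts allyl into prenyl and returns 7.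

3. Step 9. The risk is acid-promoted addition of the liberated phenol, or of solvent, to the prenyl alkene (chroman formation or hydration) competing with pyranone closure. The fallback sets out from 13 and returns at 16, and uses no protic acid. MOM cleavage of 13 under Lewis-acid conditions (ZnBr2, n-PrSH, CH2Cl2, 0 °C) gives the hydrogen-bonded 1-[2-hydroxy-4-methoxy-3-(3-methylbut-2-enyl)phenyl]-2-(2,4,5-trimethoxyphenyl)ethanone F8. Heating F8 with DMF dimethyl acetal (toluene, 90 °C) forms enaminone 15, which should cyclise thermally with loss of dimethylamine to 16.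

**Further compounds**

F1 | step 7 | [4-methoxy-2-(methoxymethoxy)-3-(3-methylbut-2-enyl)phenyl]magnesium chloride | COCOc1c([Mg]Cl)ccc(OC)c1CC=C(C)C
F2 | step 7 | 4-methoxy-2-(methoxymethoxy)-3-(3-methylbut-2-enyl)benzaldehyde | COCOc1c(C=O)ccc(OC)c1CC=C(C)C
F3 | step 7 | racemic 1-[4-methoxy-2-(methoxymethoxy)-3-(3-methylbut-2-enyl)phenyl]-2-(2,4,5-trimethoxyphenyl)ethanol | COCOc1c(C(O)Cc2cc(OC)c(OC)cc2OC)ccc(OC)c1CC=C(C)C
F4 | step 3 | 2-iodo-5-methoxyphenol | COc1ccc(I)c(O)c1
F5 | step 3 | 1-iodo-4-methoxy-2-(prop-2-enyloxy)benzene | C=CCOc1cc(OC)ccc1I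
F6 | step 3 | 6-iodo-3-methoxy-2-(prop-2-enyl)phenol | C=CCc1c(O)c(I)ccc1OC
F7 | step 3 | 1-iodo-4-methoxy-2-(methoxymethoxy)-3-(prop-2-enyl)benzene | C=CCc1c(OCOC)c(I)ccc1OC
F8 | step 9 | 1-[2-hydroxy-4-methoxy-3-(3-methylbut-2-enyl)phenyl]-2-(2,4,5-trimethoxyphenyl)ethanone | COc1ccc(C(=O)Cc2cc(OC)c(OC)cc2OC)c(O)c1CC=C(C)C
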